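- In a one-step world each D takes one Q, becomes J and rests, so Q charged beyond D just idles. The ochre and teal runs refuse that picture: in teal, J still falls from 84.8% to 66.0% with D read at 0%.

| setting | ochre | teal | flask |
|---|---|---|---|
| D | 0.010 M | 0.015 M | 0.020 M |
| Q | 0.021 M (in portions, 4) | 0.021 M (in portions, 4) | 0.0210 M (in portions, 4) |
| remark | run made earlier; portions every 25 s | run made earlier; portions every 25 s | the portions of Q follow each other after 25 s, the first at the start |
| time |  |  | 2.5 h |

| run | time / min | D / % | J / % |
|---|---|---|---|
| ochre | 8.00 | 0 | 89.6 |
| ochre | 25.0 | 0 | 72.5 |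
| ochre | 40.0 | 0 | 60.2 |
| ochre | 60.0 | 0.1 | 50.5 |
| ochre | 90.0 | 0.1 | 39.7 |
| ochre | 120 | 0.5 | 32.4 |
| teal | 10.0 | 1.3 | 93.6 |
| teal | 15.0 | 0.4 | 90.3 |
| teal | 25.0 | 0.4 | 84.8 |
| teal | 40.0 | 0.7 | 78.6 |
| teal | 80.0 | 0 | 69.3 |
| teal | 120 | 0 | 66.0 |

(scatter of a reading: 0.5 percentage points)

- as a solid, counted per litre of solution: D
- at the start none of D is in solution
- what has only dissolved of D counts as not reacted
- the reaction counts as stopped when no species that holds the D changes by six tenths of a point or more over the second half of the time

- at 2.5 h, what has stopped the reaction, if anything has (for what has run out or reacted, a solid counts together with what of it has only dissolved) (all of D has reacted / it is still moving / forward and back rates have come level)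
- part of the D that has turned into other species by 2.5 h (what has only dissolved does not count)
- the J standing at 2.5 h, as a percentage of the D charged

- A Q molecule therefore meets a fork: it takes a fresh D, or it takes a J.
- The quantity to carry is the surplus: the Q charge over the D charge, minus one. It is the fraction of the D charge that can take a second Q once each D has had its first, and J then ends at one minus the surplus.
- Teal has a surplus of 40.0%, so its J heads for 60.0%. The gap above that level shrinks with a time constant of 66.9 min. Teal's D reads 1.3% by 10.0 min, a time shorter than that constant, so my reading of teal is that the fork favours D strongly.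
- The decision concerns the next flask: keep 0.0210 M of Q against 0.020 M of D for 2.5 h, or trim Q? Its surplus is 5.00%, so J ends near 95.0%.
- Taking the loss as proportional to J and to the Q left, the pseudo-first-order time constant goes inversely with the standing J. Teal's J lay near 75.4% of 0.015 M, and the flask's should stand near 95.0% of 0.020 M, so my estimate for the flask is 39.8 min. The flask's run lasts 3.77 such constants, which by this estimate leaves 0.115% of the D charge in unspent surplus. So my choice is to keep the recipe and expect D fully reacted.
- The forecast names "all of D has reacted", with conversion 98.5% (96% to 100%) and J 90% (86% to 95%), lower than my figure, and it says: "This choice is a judgement, not something the data prove."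
- The flask gives "all of D has reacted", conversion 100% and J 95.0%.

    Z + Q → J + X (k = 63.0 L mol⁻¹ s⁻¹)
    2 Z → E (k = 0.140 L mol⁻¹ s⁻¹)
    D ⇌ Z, rate k3*(cs3 - [Z]) while solid is left; crystals form when [Z] > cs3 (solubility = 2.70 mM, k = 0.0590 s⁻¹)
    Q + J → G (k = 0.0240 L mol⁻¹ s⁻¹)

- Half of the turnover of Z + Q → J + X is done by 1.25 min, far earlier than the 0.312 h of Q + J → G, while 2 Z → E turns over 0.0212% and leaves J where it stands. At 2.5 h G holds 4.97%, matching the surplus, and Q is at 0.065% of its charge, with the half-life of J by that step, 24 d, long against 2.5 h.
- With 0.084 M of Q the surplus is 320%, beyond the whole D charge, so J should vanish and 52.4% of the Q should stay. That flask computes J at 0.00552% and Q at 52%.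

The readings come from a simulation with constants of no real substance; the scatter is artificial.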